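A direct plan would make the ether by SNAr on ring A: 1-fluoro-4-propylbenzene A1 would be formylated twice beside fluorine (two cryogenic ortho-lithiations, with an acetal put on and taken off) to 2-fluoro-5-propylbenzene-1,3-dicarbaldehyde A2.
5-Hydroxyvanillin A3 would be monobenzylated at O4, homologated by Wittig olefination and reduced to methyl 3-[4-(benzyloxy)-3-hydroxy-5-methoxyphenyl]propanoate A4, whose phenoxide would displace the fluoride of A2 to give the diaryl ether dialdehyde A5.
A double Dakin-type oxidation of A5, double O-methylation, ester reduction and hydrogenolysis would end at the target, about eleven steps in all.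
Weak step, the double aryl-migration oxidation of A5: two Baeyer–Villiger events with excess peracid on a crowded ring beside an electron-rich ring, late in the route, where every hydride migration or ring oxidation is a loss.
Weak stretch, the run-up to ring A: two lithiation/formylations, an acetalisation, the oxidation and a methylation serve only to place two methoxy groups beside the ether oxygen; the formyl groups are activating groups that build nothing.
Weak step, the monobenzylation of A3: it must tell two phenols apart by acidity alone, and the benzyl group is then carried through eight steps to a separate final deprotection.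

**Retrosynthetic overview**
Ring A (2,6-dimethoxy-4-propylphenoxy, C1 bears the ether oxygen) is the intact skeleton of a commercial phenol; ring B (chain at C1, OMe at C3, OH at C4, ether at C5) carries a free OH directly beside the ether carbon.
This C4–OH/C5–OAr pair is read as the retron of a carbenoid O–H insertion: the only skeletal bond made is O–C5 of ring B, from the ortho-quinone diazide of ring B (diazo carbon = C5, carbonyl oxygen = the later C4–OH) and the O–H of the ring A phenol.
No ring is built: both rings are bought with their oxygens in place; ring B becomes the diazide by nitration ortho to OH, reduction and diazotisation, and one ester reduction follows the coupling.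
The design needs no activating formyl groups, no aryl-migration oxidation, no late methylation and no phenol protecting group; it is a two-electron counterpart of the presumed biosynthetic 4-O-5 phenol coupling, with a carbene in place of the C5 radical.

Key step: step 4

Remark: methyl dihydroferulate and 4-propylsyringol are taken as catalogue compounds; the ortho-quinone diazide is treated as a light-sensitive, potentially energetic diazo compound that is made and used cold, in solution and without storage.

Step 1
Reactants: 1 methyl 3-(4-hydroxy-3-methoxyphenyl)propanoate (methyl dihydroferulate)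
Product: 2 methyl 3-(4-hydroxy-3-methoxy-5-nitrophenyl)propanoate
Conditions: 65% HNO3 (1.05 equiv), AcOH, 10 °C
Reagents that add atoms: nitric acid, O[N+](=O)[O-]
Why: Electrophilic aromatic nitration of a phenol: the free OH is the strongest director and its para position carries the chain, so the nitro group should enter the open ortho position C5, and the hydrogen-bonded, deactivated nitrophenol should resist a second nitration.

Step 2
Reactants: 2 methyl 3-(4-hydroxy-3-methoxy-5-nitrophenyl)propanoate
Product: 3 methyl 3-(3-amino-4-hydroxy-5-methoxyphenyl)propanoate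
Conditions: H2 (1 atm), 10% Pd/C, MeOH, rt; filtered under N2 and used at once
Reagents that add atoms: none
Why: Catalytic hydrogenation reduces the nitro group to the amine while the ester and the aryl methyl ether are inert; the air-sensitive ortho-aminophenol is not stored.

Step 3
Reactants: 3 methyl 3-(3-amino-4-hydroxy-5-methoxyphenyl)propanoate
Product: 5 methyl 3-(3-diazo-5-methoxy-4-oxocyclohexa-1,5-dien-1-yl)propanoate, via 2-hydroxyarenediazonium chloride 4 (not isolated)
Conditions: NaNO2 (1.05 equiv), 2 M aq. HCl/MeCN, 0 °C; then NaHCO3 to pH 7, extraction into CH2Cl2, Na2SO4, dark, below 10 °C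
Reagents that add atoms: sodium nitrite, [Na+].[O-]N=O
Why: Diazotisation of an ortho-aminophenol; on neutralisation the 2-hydroxyarenediazonium ion loses its phenolic proton and should give the neutral, extractable ortho-quinone diazide (diazo oxide).

Step 4
Reactants: 5 methyl 3-(3-diazo-5-methoxy-4-oxocyclohexa-1,5-dien-1-yl)propanoate; 6 2,6-dimethoxy-4-propylphenol (4-propylsyringol)
Product: 7 methyl 3-[3-(2,6-dimethoxy-4-propylphenoxy)-4-hydroxy-5-methoxyphenyl]propanoate
Conditions: Rh2(OAc)4 (2 mol %), 6 (3 equiv), CH2Cl2, 40 °C, slow addition of 5 over 3 h, dark, N2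
Reagents that add atoms: none
Why: Proposed new method: dirhodium tetraacetate should expel N2 from the diazo carbon of 5 (C5 of ring B) to give an electrophilic ortho-quinoid carbenoid; the phenol oxygen of 6 adds to this carbon, and a 1,4-proton shift from the oxonium to the neighbouring carbonyl oxygen re-aromatises ring B, so that the C5–O(ring A) bond and the free C4–OH are formed in the same event, driven by aromatisation and loss of N2. The closest known reaction type is the dirhodium-catalysed O–H insertion of alpha-diazo carbonyl compounds into phenols and alcohols, together with carbene transfer from quinone diazides to alkenes and arenes; the step extends it to a monocyclic ortho-quinone diazide and a hindered phenol. No ring is closed and no stereocentre is formed. The selectivity needed is O–H insertion over attack at a ring carbon of 6, over insertion into the new phenol of 7 and over Wolff ring contraction of 5: in 6 both ortho positions (OMe) and the para position (propyl) are blocked, which leaves oxygen as the only open nucleophilic site and also excludes azo coupling, the threefold excess of 6 with slow addition of 5 disfavours reaction with 7 and carbene dimerisation, and the ring contraction needs light or temperatures well above 40 °C. The position of the ether on ring B cannot vary, because it is the carbon that carried the nitro group.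

Step 5
Reactants: 7 methyl 3-[3-(2,6-dimethoxy-4-propylphenoxy)-4-hydroxy-5-methoxyphenyl]propanoate
Product: 8 2-(2,6-dimethoxy-4-propylphenoxy)-4-(3-hydroxypropyl)-6-methoxyphenol (target)
Conditions: LiAlH4 (2.5 equiv), THF, 0 °C to rt; aq. Rochelle salt, then dilute HCl to pH 4
Reagents that add atoms: none
Why: Hydride reduction of the methyl ester gives the primary alcohol; the phenol is carried as its aluminium phenoxide and set free on acidic work-up, and the diaryl and methyl ethers are inert.

**Compound list**
1 | methyl 3-(4-hydroxy-3-methoxyphenyl)propanoate (methyl dihydroferulate) | COC(=O)CCc1ccc(O)c(OC)c1 | starting material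
2 | methyl 3-(4-hydroxy-3-methoxy-5-nitrophenyl)propanoate | COC(=O)CCc1cc(OC)c(O)c([N+](=O)[O-])c1 | intermediate
3 | methyl 3-(3-amino-4-hydroxy-5-methoxyphenyl)propanoate | COC(=O)CCc1cc(N)c(O)c(OC)c1 | intermediate
4 | 2-hydroxy-3-methoxy-5-(3-methoxy-3-oxopropyl)benzenediazonium chloride (not isolated) | COC(=O)CCc1cc(OC)c(O)c([N+]#N)c1.[Cl-] | intermediate
5 | methyl 3-(3-diazo-5-methoxy-4-oxocyclohexa-1,5-dien-1-yl)propanoate (ortho-quinone diazide of ring B) | COC(=O)CCC1=CC(=[N+]=[N-])C(=O)C(OC)=C1 | intermediate
6 | 2,6-dimethoxy-4-propylphenol (4-propylsyringol) | CCCc1cc(OC)c(O)c(OC)c1 | starting material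
7 | methyl 3-[3-(2,6-dimethoxy-4-propylphenoxy)-4-hydroxy-5-methoxyphenyl]propanoate | CCCc1cc(OC)c(Oc2cc(CCC(=O)OC)cc(OC)c2O)c(OC)c1 | intermediate
8 | 2-(2,6-dimethoxy-4-propylphenoxy)-4-(3-hydroxypropyl)-6-methoxyphenol | CCCc1cc(OC)c(Oc2cc(CCCO)cc(OC)c2O)c(OC)c1 | target

**Step count**
Total steps: 5. Longest linear sequence: 5 steps (1 to 2 to 3 to 5 to 7 to 8; 6 enters in step 4).

**Steps most likely to fail**

Step 4 (Proposed new method). The carbenoid may form too slowly, so that the diazide is lost by ring contraction or carbene dimerisation. The electron-rich phenol 6 may instead reduce the diazide by electron transfer, or the carbenoid may be taken by the phenol of the product. The fallback uses the known copper-catalysed Ullmann-type ether synthesis and sets out from 1. Ortho-iodination (I2, NaHCO3, THF/H2O, rt) should give methyl 3-(4-hydroxy-3-iodo-5-methoxyphenyl)propanoate F1. Protection (MOMCl, iPr2NEt, CH2Cl2) gives methyl 3-[3-iodo-5-methoxy-4-(methoxymethoxy)phenyl]propanoate F2. Coupling with 6 (CuI, picolinic acid, K3PO4, DMSO, 90 °C) gives methyl 3-[3-(2,6-dimethoxy-4-propylphenoxy)-5-methoxy-4-(methoxymethoxy)phenyl]propanoate F3. Acetal cleavage (cat. HCl, MeOH, 40 °C) comes back to the route at 7.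

Step 3. The diazonium ion may azo-couple with aminophenol that is not yet diazotised, and the electron-rich diazide may lose nitrogen during neutralisation and concentration. The fallback sets out from 3 and leaves carbene chemistry for a metal-free arylation with a diaryliodonium salt. The acidic solution of 4 is not neutralised but treated with KI (Sandmeyer-type iododediazoniation), which should give methyl 3-(4-hydroxy-3-iodo-5-methoxyphenyl)propanoate F1. Acylation (PivCl, Et3N, cat. DMAP, CH2Cl2) gives methyl 3-[4-(2,2-dimethylpropanoyloxy)-3-iodo-5-methoxyphenyl]propanoate F4. One-pot oxidation and arylation (mCPBA, TsOH·H2O, MeCN; then 1,3,5-trimethoxybenzene) gives [2-(2,2-dimethylpropanoyloxy)-3-methoxy-5-(3-methoxy-3-oxopropyl)phenyl](2,4,6-trimethoxyphenyl)iodonium 4-methylbenzenesulfonate F5. O-Arylation of 6 (K2CO3, MeCN, 50 °C), in which the trimethoxyphenyl group stays on iodine, gives methyl 3-[3-(2,6-dimethoxy-4-propylphenoxy)-4-(2,2-dimethylpropanoyloxy)-5-methoxyphenyl]propanoate F6. The LiAlH4 conditions of step 5 then cleave the pivalate and reduce the methyl ester in one operation, so the detour comes back to the route at 8.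

Step 1. The electron-rich guaiacol ring may be oxidised to quinones, and some nitration may occur para to the methoxy group. The fallback sets out from 1 and replaces nitration by azo coupling followed by reductive cleavage. Coupling of 1 with diazotised sulfanilic acid (aq. Na2CO3, 0 °C) should take place at the open position ortho to the phenoxide and give 4-[(E)-[2-hydroxy-3-methoxy-5-(3-methoxy-3-oxopropyl)phenyl]diazenyl]benzenesulfonic acid F7. Reduction of the azo bond (Na2S2O4, aq. MeOH, or the hydrogenation conditions of step 2) gives the aminophenol, with a water-soluble by-product, and comes back to the route at 3.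

**Further compounds**
F1 | step 4 | methyl 3-(4-hydroxy-3-iodo-5-methoxyphenyl)propanoate | COC(=O)CCc1cc(I)c(O)c(OC)c1
F2 | step 4 | methyl 3-[3-iodo-5-methoxy-4-(methoxymethoxy)phenyl]propanoate | COCOc1c(I)cc(CCC(=O)OC)cc1OC
F3 | step 4 | methyl 3-[3-(2,6-dimethoxy-4-propylphenoxy)-5-methoxy-4-(methoxymethoxy)phenyl]propanoate | CCCc1cc(OC)c(Oc2cc(CCC(=O)OC)cc(OC)c2OCOC)c(OC)c1
F4 | step 3 | methyl 3-[4-(2,2-dimethylpropanoyloxy)-3-iodo-5-methoxyphenyl]propanoate | COC(=O)CCc1cc(I)c(OC(=O)C(C)(C)C)c(OC)c1
F5 | step 3 | [2-(2,2-dimethylpropanoyloxy)-3-methoxy-5-(3-methoxy-3-oxopropyl)phenyl](2,4,6-trimethoxyphenyl)iodonium 4-methylbenzenesulfonate | COC(=O)CCc1cc([I+]c2c(OC)cc(OC)cc2OC)c(OC(=O)C(C)(C)C)c(OC)c1.Cc1ccc(S(=O)(=O)[O-])cc1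
F6 | step 3 | methyl 3-[3-(2,6-dimethoxy-4-propylphenoxy)-4-(2,2-dimethylpropanoyloxy)-5-methoxyphenyl]propanoate | CCCc1cc(OC)c(Oc2cc(CCC(=O)OC)cc(OC)c2OC(=O)C(C)(C)C)c(OC)c1
F7 | step 1 | 4-[(E)-[2-hydroxy-3-methoxy-5-(3-methoxy-3-oxopropyl)phenyl]diazenyl]benzenesulfonic acid | COC(=O)CCc1cc(OC)c(O)c(/N=N/c2ccc(S(=O)(=O)O)cc2)c1
A1 | direct plan | 1-fluoro-4-propylbenzene | CCCc1ccc(F)cc1
A2 | direct plan | 2-fluoro-5-propylbenzene-1,3-dicarbaldehyde | CCCc1cc(C=O)c(F)c(C=O)c1
A3 | direct plan | 3,4-dihydroxy-5-methoxybenzaldehyde (5-hydroxyvanillin) | COc1cc(C=O)cc(O)c1O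
A4 | direct plan | methyl 3-[4-(benzyloxy)-3-hydroxy-5-methoxyphenyl]propanoate | COC(=O)CCc1cc(O)c(OCc2ccccc2)c(OC)c1
A5 | direct plan | methyl 3-[4-(benzyloxy)-3-(2,6-diformyl-4-propylphenoxy)-5-methoxyphenyl]propanoate | CCCc1cc(C=O)c(Oc2cc(CCC(=O)OC)cc(OC)c2OCc2ccccc2)c(C=O)c1
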